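## Structural features

Compound 15 is a 1-aryltetralin cyclolignan. Aromatic ring A (C4a, C5, C6, C7, C8, C8a; OMe on C6 and C8, OH on C7) is fused through C4a–C8a to the saturated ring B (C1, C2, C3, C4). C1 carries the pendant ring C (4-hydroxy-3,5-dimethoxyphenyl), and C2 and C3 each carry CH2OH.

The stereocentres C1 (S), C2 (R) and C3 (R) are contiguous and all-trans (ring C up, C2–CH2OH down, C3–CH2OH up). All three substituents can therefore sit (pseudo)equatorial on the half-chair of ring B.

Three groups are fragile. The two 2,6-dimethoxyphenols are very easily oxidised at their para-benzylic positions (C1–H for ring C, C4–H for ring A). The C1–H bond is doubly benzylic. The oxygens of the 1,4-diol lie within reach of any cation at C1 or C4.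

The real difficulty is the contiguous triad in one absolute sense, together with the crowded diarylmethine bond C1–C8a, which lies ortho to the C8 methoxy group.

Rings A and C have the same oxygenation pattern, and the chains C4–C3–CH2OH and C1–C2–CH2OH are the same. Hence 15 consists of two identical C6–C3 halves joined twice, at C2–C3 and at C1–C8a.

The key step exploits the C2–C3 bond of ring B. Once C1–C8a is opened, a C2 axis passes through the midpoint of C2–C3, and the two carbons become homotopic with the same descriptor (R). Each stands alpha to a carbon (its CH2OH) that can be a carboxyl carbon, so both are donor carbons of like polarity.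

## Logic of the disconnections

**15 back to 12 (through 14 and 13).**
- Bond cut: C1–C8a, which opens ring B.
- Reason: this bond hides the symmetry. Without it both arenes are alike, both benzylic carbons are CH2, and C1 is no longer a stereocentre.
- Gain: one ring and one of three stereocentres vanish, and 15 becomes the C2-symmetric 12 with homotopic halves.
- Demand: exactly one benzylic CH2 must be raised to the cation level (13). Capture by oxygen (14) must remain reversible. The C–C bond must form ortho to a methoxy group, and C1 must be set by C2. Which CH2 and which ortho carbon react is immaterial, because both pairs are equivalent. The oxidation must, however, stop after one event.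

**12 back to 11.**
- Bonds cut (forward sense): the two phenolic O–CH2Ph bonds.
- Reason: free phenols would be the first site of attack in the oxidative key step.
- Gain: none in the skeleton. The change only makes the key step possible.
- Demand: neutral, reductive unmasking that leaves the two ArCH2–C bonds alone.

**11 back to 10.**
- Bonds cut (forward sense): the two exocyclic acyl C–N bonds. The carbinol carbons are taken back to imide carbonyls.
- Reason: at the acyl level C2 and C3 become enolisable alpha carbons, and a stereodirecting group sits next to each.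
- Gain: the functional groups of 11 are traced to one repeated unit.
- Demand: both hindered imides must be reduced without epimerisation and with release of 5.

**10 back to 7 plus 7 (key disconnection).**
- Bond cut: C2–C3, on the C2 axis.
- Reason: it is the only bond whose removal gives two identical fragments. It is flanked by both stereocentres that control the third.
- Gain: the carbon count is halved, two stereocentres disappear together, and one monomer with an achiral chain remains.
- Demand: two alpha carbons of like (donor) polarity must be joined, which requires removal of two electrons. Each carbon must bond through the same face relative to its own auxiliary.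
- Named by its key step and precursor alone, the route is the oxidative homocoupling of the enolate of 7 with itself. That sentence does not describe the plan under Alternative 1.

**7 back to 4 plus 5.**
- Bond cut: the imide N–acyl bond.
- Reason and gain: it separates the commercial stereocontrol element 5 from an achiral acid.
- Demand: acylation at nitrogen without touching the stereocentre of 5.

**4 back to 2 and 1.**
- Bonds cut: the O–CH2Ph bond, then (retro-hydrogenation) the two C–H bonds at the side-chain carbons.
- Reason and gain: 1 already holds ring, oxygenation pattern and C3 chain, that is every carbon of one half of 15.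
- Demand: the alkene must be saturated before the benzyl ether is put on, so that the ether is never exposed to hydrogenation at this stage.

## Other disconnections considered

Alternative 1: Cut C1–C8a last at the lactone level, and before it C1–C2. The forward key step is the acid-induced Friedel–Crafts cyclisation of the benzylic alcohol A1 (assembled by alkylation and aldol chemistry on a butyrolactone core) to the trans-fused aryltetralin lactone A2. Hydride reduction and debenzylation follow. This is the plan that comes to mind first. It should be dependable, because the C1 cation is well stabilised and the closure is governed by C2. It is set aside on structure and step economy: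
- The two identical halves of 15 enter as two different building blocks, one as a nucleophile and one as an electrophile.
- C3, C2 and C1 are set in three separate operations.
- The enantiopure monosubstituted lactone core alone should cost about as many steps as the chosen route needs to reach 10.

Alternative 2: Cut C2–C3 and C1–C8a together. The forward key step is the one-electron oxidation of methyl sinapate A3. Two phenoxyl radicals join at their side-chain beta carbons to the bis-quinone methide A4, which cyclises to the 1,2-dihydronaphthalene A5. The cascade makes more bonds than the chosen key step but settles fewer stereocentres: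
- In A4 the future ring A is a quinone methide and not a nucleophile. It regains aromaticity only by losing the hydrogen on C3.
- C3 is thus erased, and A5 stands two hydrogens above the oxidation level of 15.
- C3 would have to be reset by hydrogenation of a conjugated trisubstituted alkene, under the weak bias of C1 and C2.
- The radical union takes place between free planar species far from any directing group, so no dependable handle on the absolute configuration exists. A resolution would be needed.

Alternative 3: Cut C1–C2 and C3–C4. The forward key step is strain release. Thermal conrotatory opening of the 1-arylbenzocyclobutene A6 gives the outward o-quinodimethane A7. This is trapped in a Diels–Alder reaction by the fumarate of methyl (S)-lactate A8, giving the diester A9. The plan is set aside for three reasons: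
- A6 is a pentasubstituted arene with a strained ring that already contains both aryl–C1 bonds. Its preparation should be longer than the whole chosen route, and it uses no symmetry.
- The outward rotation that gives the reactive diene pushes ring C against the C8 methoxy group.
- With a trans dienophile one ester must be endo and the other exo. The 1,2-trans versus 1,2-cis outcome, and the absolute sense, would then rest on small energy differences at high temperature.

Key step: step 4

Remark on the chemistry: the given SMILES corresponds to (1S,2R,3R) in tetralin numbering, the all-trans isomer. Compounds 1 (E isomer) and 5 are taken as commercial.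

## Steps

Step 1
Reactants: 1 (E)-sinapic acid
Product: 2 3-(4-hydroxy-3,5-dimethoxyphenyl)propanoic acid
Conditions: H2 (1 atm), 10% Pd/C, MeOH, rt
Reagents that add atoms: none
Why: Heterogeneous catalytic hydrogenation of a cinnamic acid C=C bond; arene, phenol and acid are inert under these conditions and no stereocentre is formed.

Step 2
Reactants: 2 3-(4-hydroxy-3,5-dimethoxyphenyl)propanoic acid
Product: 4 3-[4-(benzyloxy)-3,5-dimethoxyphenyl]propanoic acid, via benzyl ester 3 (not isolated)
Conditions: BnBr (2.3 equiv), K2CO3, DMF, 60 °C; then aq NaOH, MeOH, 50 °C; HCl to pH 2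
Reagents that add atoms: benzyl bromide, BrCc1ccccc1; sodium hydroxide, [Na+].[OH-]
Why: Williamson etherification of the phenoxide, in which the carboxylate is benzylated as well, so ester 3 is saponified in the same flask while the aryl benzyl ether is inert to hydroxide. The ether masks the phenol, which would otherwise be the most oxidisable site in step 4.

Step 3
Reactants: 4 3-[4-(benzyloxy)-3,5-dimethoxyphenyl]propanoic acid; 5 (4S)-4-isopropyl-1,3-oxazolidin-2-one
Product: 7 (4S)-3-{3-[4-(benzyloxy)-3,5-dimethoxyphenyl]propanoyl}-4-isopropyl-1,3-oxazolidin-2-one, via mixed pivalic anhydride 6 (not isolated)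
Conditions: PivCl, Et3N, THF, −20 °C; then LiCl, 5, −20 °C → rt
Reagents that add atoms: none
Why: Mixed-anhydride N-acylation of an oxazolidinone (LiCl/Et3N variant); the nitrogen attacks the unhindered carbonyl of 6 and the stereocentre of 5 is not involved.

Step 4
Reactants: 7 (4S)-3-{3-[4-(benzyloxy)-3,5-dimethoxyphenyl]propanoyl}-4-isopropyl-1,3-oxazolidin-2-one (two molecules)
Product: 10 (2R,3R)-2,3-bis[4-(benzyloxy)-3,5-dimethoxybenzyl]-1,4-bis[(4S)-4-isopropyl-2-oxo-1,3-oxazolidin-3-yl]butane-1,4-dione, via lithium (Z)-enolate 8 (not isolated), via trichlorotitanium (Z)-enolate 9 (not isolated)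
Conditions: LDA (1.1 equiv), THF, −78 °C; TiCl4 (1.1 equiv), −78 °C → rt; aq NH4Cl
Reagents that add atoms: none
Why: LDA gives the chelated (Z)-enolate 8 and TiCl4 converts it into 9, in which inner-sphere electron transfer from the enolate ligand to Ti(IV) (which leaves as Ti(III)) puts spin density on the alpha carbon, so that two carbons that were both nucleophiles combine to the C2–C3 sigma bond. The closest known reaction type is the oxidative homocoupling of metal enolates of chiral N-acyloxazolidinones with Ti(IV), Cu(II) or I(III) oxidants, which is established for 3-arylpropanoyl imides, the substrate class of 7. No ring is closed; the step joins the two C6–C3 halves and so assembles every carbon of 15 with only one C–C bond left to make. Each of the two new stereocentres is controlled by its own auxiliary: in the O,O-chelate the isopropyl group on C4 of the oxazolidinone covers one face of the alpha carbon, each partner bonds through its open face (the face used in Evans alkylations of (4S)-imides), and with the priorities C=O > CH > CH2Ar this means R at both carbons. The selectivity needed is (R,R) over (R,S) and (S,S): the first error needs one partner and the second both partners to bond through a covered face, so the wrong absolute sense is suppressed twice over. All three are diastereomers because of the auxiliaries, so 10 can be freed of the others by crystallisation or chromatography and should carry full enantiopurity forward. Chemoselectivity rests on the benzyl ethers, which remove the phenol as the most oxidisable site, on the much lower oxidation potential of an enolate compared with a trialkoxyarene, and on THF, which tempers the Lewis acidity of TiCl4 towards the ethers.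

Step 5
Reactants: 10 (2R,3R)-2,3-bis[4-(benzyloxy)-3,5-dimethoxybenzyl]-1,4-bis[(4S)-4-isopropyl-2-oxo-1,3-oxazolidin-3-yl]butane-1,4-dione
Product: 11 (2R,3R)-2,3-bis[4-(benzyloxy)-3,5-dimethoxybenzyl]butane-1,4-diol
Conditions: LiBH4, THF/MeOH (20:1), 0 °C → rt; aq NaOH work-up
Reagents that add atoms: none
Why: Reductive cleavage of N-acyloxazolidinones with borohydride, in which hydride adds to the more electrophilic exocyclic carbonyl and the auxiliary 5 leaves and can be recovered. The medium is not basic enough to enolise C2 or C3, so both centres should be retained.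

Step 6
Reactants: 11 (2R,3R)-2,3-bis[4-(benzyloxy)-3,5-dimethoxybenzyl]butane-1,4-diol
Product: 12 (2R,3R)-2,3-bis(4-hydroxy-3,5-dimethoxybenzyl)butane-1,4-diol
Conditions: H2 (1 atm), 10% Pd/C, MeOH/EtOAc, rt
Reagents that add atoms: none
Why: Hydrogenolysis of aryl benzyl ethers; the ArCH2–C bonds carry no heteroatom and are not cleaved, and no stereocentre is touched.

Step 7
Reactants: 12 (2R,3R)-2,3-bis(4-hydroxy-3,5-dimethoxybenzyl)butane-1,4-diol
Product: 15 (1S,2R,3R)-lyoniresinol, via p-quinone methide 13 (not isolated), via tetrahydrofuran lignan 14 (not isolated)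
Conditions: DDQ (1.0 equiv), MeCN, 0 °C, until the oxidant is consumed; then TsOH·H2O (20 mol%), rt
Reagents that add atoms: none
Why: Quinone dehydrogenation of a 4-alkyl-2,6-dimethoxyphenol gives 13, which the hydroxyl group of the other half captures (5-exo oxa-1,6-addition) as 14; acid, added only after the oxidant is spent so that the tetralin never meets it, re-ionises the benzylic C–O bond and the cation is taken irreversibly by the second arene (intramolecular Friedel–Crafts alkylation, the known acid isomerisation of 7,9'-epoxylignans to aryltetralins). C1 is set by C2: in the half-chair transition state with the C2 and C3 substituents equatorial, ring C takes the pseudo-equatorial place anti to C2–CH2OH, which is 1,2-trans and hence (1S). The two benzylic CH2 groups of 12 are homotopic and the two ortho carbons of the attacking ring are equivalent, so only one constitution can result.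

## Compound list

1 | (E)-sinapic acid, (2E)-3-(4-hydroxy-3,5-dimethoxyphenyl)prop-2-enoic acid | COc1cc(/C=C/C(=O)O)cc(OC)c1O | starting material
2 | 3-(4-hydroxy-3,5-dimethoxyphenyl)propanoic acid | COc1cc(CCC(=O)O)cc(OC)c1O | intermediate
3 | benzyl 3-[4-(benzyloxy)-3,5-dimethoxyphenyl]propanoate | COc1cc(CCC(=O)OCc2ccccc2)cc(OC)c1OCc1ccccc1 | intermediate
4 | 3-[4-(benzyloxy)-3,5-dimethoxyphenyl]propanoic acid | COc1cc(CCC(=O)O)cc(OC)c1OCc1ccccc1 | intermediate
5 | (4S)-4-isopropyl-1,3-oxazolidin-2-one | CC(C)[C@H]1COC(=O)N1 | starting material
6 | 3-[4-(benzyloxy)-3,5-dimethoxyphenyl]propanoic pivalic anhydride | COc1cc(CCC(=O)OC(=O)C(C)(C)C)cc(OC)c1OCc1ccccc1 | intermediate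
7 | (4S)-3-{3-[4-(benzyloxy)-3,5-dimethoxyphenyl]propanoyl}-4-isopropyl-1,3-oxazolidin-2-one | COc1cc(CCC(=O)N2[C@@H](C(C)C)COC2=O)cc(OC)c1OCc1ccccc1 | intermediate
8 | lithium (Z)-enolate of 7 | [Li+].[O-]/C(=C\Cc1cc(OC)c(OCc2ccccc2)c(OC)c1)N1[C@@H](C(C)C)COC1=O | intermediate
9 | trichlorotitanium(IV) (Z)-enolate of 7 | Cl[Ti](Cl)(Cl)O/C(=C\Cc1cc(OC)c(OCc2ccccc2)c(OC)c1)N1[C@@H](C(C)C)COC1=O | intermediate
10 | (2R,3R)-2,3-bis[4-(benzyloxy)-3,5-dimethoxybenzyl]-1,4-bis[(4S)-4-isopropyl-2-oxo-1,3-oxazolidin-3-yl]butane-1,4-dione | O=C(N1[C@@H](C(C)C)COC1=O)[C@H](Cc1cc(OC)c(OCc2ccccc2)c(OC)c1)[C@@H](Cc1cc(OC)c(OCc2ccccc2)c(OC)c1)C(=O)N1[C@@H](C(C)C)COC1=O | intermediate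
11 | (2R,3R)-2,3-bis[4-(benzyloxy)-3,5-dimethoxybenzyl]butane-1,4-diol | OC[C@H](Cc1cc(OC)c(OCc2ccccc2)c(OC)c1)[C@@H](Cc1cc(OC)c(OCc2ccccc2)c(OC)c1)CO | intermediate
12 | (2R,3R)-2,3-bis(4-hydroxy-3,5-dimethoxybenzyl)butane-1,4-diol | OC[C@H](Cc1cc(OC)c(O)c(OC)c1)[C@@H](Cc1cc(OC)c(O)c(OC)c1)CO | intermediate
13 | mono-p-quinone methide of 12: 4-[4-hydroxy-3-(4-hydroxy-3,5-dimethoxybenzyl)-2-(hydroxymethyl)butylidene]-2,6-dimethoxycyclohexa-2,5-dien-1-one, both stereocentres arranged as in 12 | OC[C@H](Cc1cc(OC)c(O)c(OC)c1)[C@@H](C=C1C=C(OC)C(=O)C(OC)=C1)CO | intermediate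
14 | [(2S,3R,4R)-2-(4-hydroxy-3,5-dimethoxyphenyl)-4-(4-hydroxy-3,5-dimethoxybenzyl)oxolan-3-yl]methanol | O1C[C@H](Cc2cc(OC)c(O)c(OC)c2)[C@H](CO)[C@H]1c1cc(OC)c(O)c(OC)c1 | intermediate
15 | (1S,2R,3R)-lyoniresinol, (1S,2R,3R)-1-(4-hydroxy-3,5-dimethoxyphenyl)-2,3-bis(hydroxymethyl)-6,8-dimethoxy-1,2,3,4-tetrahydronaphthalen-7-ol | COc1cc([C@H]2c3c(cc(OC)c(O)c3OC)C[C@@H](CO)[C@@H]2CO)cc(OC)c1O | target

## Step count and least certain steps

Total step count: 7. Longest linear sequence: 7 (1 to 15).

**Step 4 (key step).**
The most likely failure is erosion of the like/like selectivity, if the C–C bond forms only after the carbon radical has left the chelate. Other risks are return of the enolate to 7 by hydrogen abstraction and attack of the Lewis acid on the hindered benzyl ethers during warming.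

The fallback builds the same bond in a polar, stepwise way. It sets out from 7 and returns at 11.
- The sodium enolate of 7 would be alkylated with tert-butyl bromoacetate (Evans alkylation, same open face, hence the same R sense). This gives tert-butyl (3R)-3-[4-(benzyloxy)-3,5-dimethoxybenzyl]-4-[(4S)-4-isopropyl-2-oxo-1,3-oxazolidin-3-yl]-4-oxobutanoate F1.
- Borohydride would remove the auxiliary to give tert-butyl (3R)-3-[4-(benzyloxy)-3,5-dimethoxybenzyl]-4-hydroxybutanoate F2.
- Acid would close this to (4R)-4-[4-(benzyloxy)-3,5-dimethoxybenzyl]oxolan-2-one F3.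
- In parallel, commercial syringaldehyde would be O-benzylated to 4-(benzyloxy)-3,5-dimethoxybenzaldehyde F4. This would be reduced with NaBH4 to [4-(benzyloxy)-3,5-dimethoxyphenyl]methanol F5. PBr3 would then convert it into 2-(benzyloxy)-5-(bromomethyl)-1,3-dimethoxybenzene F6.
- The lithium enolate of F3 would be alkylated by F6 anti to the substituent on C4. This gives (3R,4R)-3,4-bis[4-(benzyloxy)-3,5-dimethoxybenzyl]oxolan-2-one F7.
- LiAlH4 would open F7 to 11.

**Step 7.**
The most likely failure is a second oxidation that competes with the first, because both phenol units are equally oxidisable and only stoichiometry separates them. Further risks are tautomerisation of the quinone methide to a styrene, which would erase C2, and dehydrogenation of ring B if oxidant and acid are present together.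

The fallback overshoots and comes back. It sets out from 12 and returns at 14.
- 12 would be oxidised exhaustively (at least two equivalents of oxidant, no acid). Both benzylic carbons are then captured by the two hydroxyl groups, and no mono-selectivity is needed. The product is the furofuran (7S,8R,7'S,8'R)-syringaresinol F8.
- Hydrogenolysis over Pd/C, stopped after one equivalent of hydrogen, would open one benzylic C–O bond to 14. The first opening should be favoured because it releases the strain of the cis-fused dioxabicyclo[3.3.0]octane. Over-reduction only leads back to 12.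
- Isolated 14 would then meet acid in the absence of any oxidant and give 15.

**Step 5.**
The most likely failure is hydride attack at the ring carbonyl of the auxiliary (endocyclic cleavage), because each exocyclic carbonyl is flanked by a fully branched alpha carbon. The reduction may also stall before both ends have reached the alcohol level.

The fallback separates cleavage and reduction. It sets out from 10 and returns at 11.
- Lithium hydroperoxide (LiOH, H2O2, THF/H2O, 0 °C) attacks the exocyclic carbonyl selectively even in hindered imides. It would give (2R,3R)-2,3-bis[4-(benzyloxy)-3,5-dimethoxybenzyl]butanedioic acid F9.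
- BH3·THF would reduce F9 to 11.

## Further compounds

F1 | step 4 | tert-butyl (3R)-3-[4-(benzyloxy)-3,5-dimethoxybenzyl]-4-[(4S)-4-isopropyl-2-oxo-1,3-oxazolidin-3-yl]-4-oxobutanoate | CC(C)(C)OC(=O)C[C@@H](Cc1cc(OC)c(OCc2ccccc2)c(OC)c1)C(=O)N1[C@@H](C(C)C)COC1=O
F2 | step 4 | tert-butyl (3R)-3-[4-(benzyloxy)-3,5-dimethoxybenzyl]-4-hydroxybutanoate | CC(C)(C)OC(=O)C[C@@H](Cc1cc(OC)c(OCc2ccccc2)c(OC)c1)CO
F3 | step 4 | (4R)-4-[4-(benzyloxy)-3,5-dimethoxybenzyl]oxolan-2-one | O=C1C[C@@H](Cc2cc(OC)c(OCc3ccccc3)c(OC)c2)CO1
F4 | step 4 | 4-(benzyloxy)-3,5-dimethoxybenzaldehyde | COc1cc(C=O)cc(OC)c1OCc1ccccc1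
F5 | step 4 | [4-(benzyloxy)-3,5-dimethoxyphenyl]methanol | COc1cc(CO)cc(OC)c1OCc1ccccc1
F6 | step 4 | 2-(benzyloxy)-5-(bromomethyl)-1,3-dimethoxybenzene | COc1cc(CBr)cc(OC)c1OCc1ccccc1
F7 | step 4 | (3R,4R)-3,4-bis[4-(benzyloxy)-3,5-dimethoxybenzyl]oxolan-2-one | O=C1OC[C@H](Cc2cc(OC)c(OCc3ccccc3)c(OC)c2)[C@H]1Cc1cc(OC)c(OCc2ccccc2)c(OC)c1
F8 | step 7 | (7S,8R,7'S,8'R)-syringaresinol | O1C[C@@H]2[C@@H](c3cc(OC)c(O)c(OC)c3)OC[C@@H]2[C@H]1c1cc(OC)c(O)c(OC)c1
F9 | step 5 | (2R,3R)-2,3-bis[4-(benzyloxy)-3,5-dimethoxybenzyl]butanedioic acid | OC(=O)[C@H](Cc1cc(OC)c(OCc2ccccc2)c(OC)c1)[C@@H](Cc1cc(OC)c(OCc2ccccc2)c(OC)c1)C(=O)O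
A1 | alternative 1 | (3S,4R)-4-[4-(benzyloxy)-3,5-dimethoxybenzyl]-3-{[4-(benzyloxy)-3,5-dimethoxyphenyl](hydroxy)methyl}oxolan-2-one, carbinol centre either way | O=C1OC[C@H](Cc2cc(OC)c(OCc3ccccc3)c(OC)c2)[C@H]1C(O)c1cc(OC)c(OCc2ccccc2)c(OC)c1
A2 | alternative 1 | trans-fused 1-aryltetralin gamma-lactone (carbonyl on C2), dibenzyl ether, C1, C2 and C3 arranged as in 15 | COc1cc([C@H]2c3c(cc(OC)c(OCc4ccccc4)c3OC)C[C@H]4COC(=O)[C@H]24)cc(OC)c1OCc1ccccc1
A3 | alternative 2 | methyl (E)-sinapate | COC(=O)/C=C/c1cc(OC)c(O)c(OC)c1
A4 | alternative 2 | dimethyl 2,3-bis[(3,5-dimethoxy-4-oxocyclohexa-2,5-dien-1-ylidene)methyl]butanedioate, racemic, threo isomer drawn | COC(=O)[C@H](C=C1C=C(OC)C(=O)C(OC)=C1)[C@@H](C=C1C=C(OC)C(=O)C(OC)=C1)C(=O)OC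
A5 | alternative 2 | dimethyl trans-7-hydroxy-1-(4-hydroxy-3,5-dimethoxyphenyl)-6,8-dimethoxy-1,2-dihydronaphthalene-2,3-dicarboxylate, racemic, one enantiomer drawn | COc1cc([C@H]2c3c(cc(OC)c(O)c3OC)C=C(C(=O)OC)[C@@H]2C(=O)OC)cc(OC)c1O
A6 | alternative 3 | 1-arylbenzocyclobutene: 4-(benzyloxy)-7-[4-(benzyloxy)-3,5-dimethoxyphenyl]-3,5-dimethoxybicyclo[4.2.0]octa-1,3,5-triene, racemic | COc1cc2CC(c3cc(OC)c(OCc4ccccc4)c(OC)c3)c2c(OC)c1OCc1ccccc1
A7 | alternative 3 | outward alpha-aryl-o-quinodimethane from A6 (aryl anti to C4a) | C=C1C=C(OC)C(OCc2ccccc2)=C(OC)/C1=C\c1cc(OC)c(OCc2ccccc2)c(OC)c1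
A8 | alternative 3 | bis[(2S)-1-methoxy-1-oxopropan-2-yl] fumarate | COC(=O)[C@H](C)OC(=O)/C=C/C(=O)O[C@@H](C)C(=O)OC
A9 | alternative 3 | Diels–Alder adduct: all-trans 1-aryltetralin-2,3-dicarboxylate of methyl (S)-lactate, dibenzyl ether, C1, C2 and C3 arranged as in 15 | COc1cc([C@H]2c3c(cc(OC)c(OCc4ccccc4)c3OC)C[C@@H](C(=O)O[C@@H](C)C(=O)OC)[C@@H]2C(=O)O[C@@H](C)C(=O)OC)cc(OC)c1OCc1ccccc1
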